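## Structural features

The target, (2S,4R,6S)-2-(3,4-dihydroxy-5-methoxyphenyl)-6-[2-(4-hydroxyphenyl)ethyl]oxan-4-ol, is a cyclised 1,7-diarylheptane. One tetrahydropyran ring (O1, C2–C6) carries the trioxygenated aryl ring directly on C2, a secondary hydroxyl on C4 and, on C6, a two-carbon chain (C7, C8) ending in a 4-hydroxyphenyl ring. The stereocentres C2, C4 and C6 are not contiguous: they alternate with the methylenes C3 and C5, and C2 and C6 are joined through O1. All three substituents are cis, that is, equatorial on one chair. The fragile parts are the catechol (easily oxidised), the three phenols (to be masked with one kind of group) and the C2–O1 bond. That bond is benzylic to an electron-rich ring, so acid can ionise it and hydrogenolysis can cleave it; at the 4-ketone stage it also opens by retro-oxa-Michael reaction. There is no quaternary carbon and no strain. The real difficulty is to fix one absolute configuration, relay it to the other two centres without scrambling, and join two different aryl-bearing halves at C4 in a controlled order. The feature used is that C4 lies between two methylenes (C3, C5), each leading to an oxygen-bearing carbon (C2, C6). C4 can therefore act as a carbonyl carbon of reversed polarity that bonds to the terminal carbons of two epoxides. Because the C2/C6 diequatorial arrangement is the thermodynamic one and the equatorial C4 alcohol is the product of axial hydride attack, only C6 has to be brought in as a stereocentre.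

## Logic of the disconnections

21 is traced to 20 by cutting the three phenolic O–CH2Ph bonds. The phenols must be masked through the organolithium and acid steps, and benzyl comes off without acid or base. The forward demand is that hydrogenolysis spare the benzylic C2–O1 bond.

20 is traced to 19 by replacing the C4–H bond with a carbonyl. This removes one stereocentre and exposes the 1,3,5-oxygen pattern with C4 at the ketone level. The forward demand is axial hydride delivery to a chair with both substituents equatorial.

19 is traced through 18 and 17 to 16 by cutting O1–C2 (conjugate-addition retron), adding water back across C2=C3 and placing a silyl group on the C6 oxygen. The ring and the C2 stereocentre disappear and only C6 remains stereodefined. The forward demands are a reversible closure that settles in the diequatorial arrangement, and loss of the C2 oxygen, never the C6 oxygen.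

16 is traced to 15 by turning the C4 carbonyl into its cyclic dithioacetal, because C4 has to be nucleophilic twice. The unmasking must neither oxidise nor halogenate the alkoxyarenes.

15 is cut at C4–C5 and at C3–C4 into 3, 8 and 11. This is the strategic cut: three fragments of similar size, each one or two steps from a catalogue compound, with C6 arriving configured and its oxygen already differentiated as a silyl ether. The forward demands are attack at the unsubstituted carbon of each epoxide and a strict order of addition. The carbon that 11 delivers as C2 becomes sp2 later, so 11 needs no defined configuration.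

3 is traced through 2 to 1 by cutting the C–Si bond; the only demand is monosilylation.

8 is traced to 7 by opening the epoxide O–CH2 bond to a chlorohydrin, and 7 through 6 to 4 and 5 by cutting C7–C8. The stereocentre then comes from the chiral pool with its C–O bond never broken. The forward demand is attack of 6 on the ring CH2 of 5 and not on CH2Cl, which would give the enantiomer.

11 is traced to 10 by removing the epoxide methylene (C2–C3 and C3–O, methylene transfer), and 10 to 9 by cutting two O–benzyl bonds. Both forward steps are routine; 11 is acid-sensitive and must be handled accordingly.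

## Other disconnections considered

Alternative 1: The cut is C2–C3, with C2 taken back to a benzylic ether CH2. The precursor is the aryl-methyl ether A2, which carries an enol acetate three atoms from the ether oxygen. In the forward step DDQ abstracts hydride from the ArCH2–O carbon, and the enol acetate carbon traps the aryl-stabilised oxocarbenium ion through a chair to give pyranone A1.
- In favour: ring, C2–C3 bond and the C2 stereocentre form in one kinetically controlled step from the single C6 centre, and the precursor is assembled by simple O-alkylation without sulfur or organolithium relay chemistry.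
- Against, here: the oxidant must select the trioxygenated benzyl ether over two O-benzyl groups and the phenethyl CH2. The remote phenol therefore has to be an ester in A2 and A1, which needs a different deprotection at the end. The 4-alkoxy group is twisted by its two neighbours, which makes hydride abstraction slower than for a simple p-alkoxybenzyl ether. The product is itself a benzylic ether exposed to the oxidant.
- Comparison: both plans rest on C6 alone and pass through a cis-2,6-pyranone, so they are equal in stereochemical economy. Setting C2 irreversibly is in principle better than relying on equilibration. The chosen plan is weakest in the regiochemistry of an aryl epoxide opening, this one in chemoselective oxidation. Step count is judged equal or one to two steps longer because of the second protecting-group type.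

Alternative 2: The cut is O1–C6 with allylic transposition. The precursor is the open-chain E-allylic diol A4 with centres at C2, C4 and C8. In the forward step Pd(II) mediates syn-oxypalladation by the C2 hydroxyl at C6 and syn-elimination of the C8 hydroxyl, transferring the C8 configuration to C6 and giving the styrenyl tetrahydropyran A3.
- In favour: C4 is already a protected carbinol, so no late ketone reduction is needed; this is better than the chosen plan on that point. The conditions are neutral, and one final hydrogenation would saturate C7=C8 and remove the benzyl groups together, so the end-game is at least equal.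
- Against, here: three stereocentres must be built separately in A4, and one of them (C8) is sacrificial. That C8 carbinol is both allylic and benzylic to a p-alkoxyphenyl ring, so ionisation could compete with the stereospecific pathway. The benzylic C2 carbinol must also be made enantioselectively and kept.
- Comparison: the stereospecific closure is mechanistically cleaner than a thermodynamic one and would be preferred if the cis/trans energy gap were small, which it is not for a diequatorial 2,6-pattern. The acyclic stereochemical work makes this route clearly longer, and the chosen plan is better on step economy.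

Alternative 3: The cut is C5–C6. The precursor is the cis-1,3-dioxane enol ether acetal A6, obtainable from an enantioenriched β-aryl-β-hydroxy acid and a 3-arylpropanal by acetalisation and carbonyl methylenation. In the forward step a Lewis acid such as Me2AlCl breaks the acetal C6–O(enol) bond, and the aluminium enolate carbon C5 adds to the oxocarbenium carbon C6 (Petasis–Ferrier rearrangement) to give pyranone A5, the same compound as 19.
- In favour: the end-game is identical to the chosen plan (equal). C2 is introduced on purpose and retained, which is better than creating and erasing a carbinol, and no HMPA, tert-butyllithium or dithiane removal is needed.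
- Against, here: the controlling centre becomes the benzylic C2–O carbon of an electron-rich arene, which must survive a strong Lewis acid that is meant to ionise the neighbouring acetal bond. The β-hydroxy acid needs an asymmetric acetate-aldol or reduction step, and the methylenation is run hot on a sensitive acetal.
- Comparison: the chosen plan keeps the stereochemical information at C6, a robust alkyl carbinol, and lets C2 follow. Overall length is judged about equal. The choice rests on where the stereochemical risk sits.

Key step: step 6

Remark on the chemistry: the constitution and descriptors of the three coupling partners were checked against the target and need no correction; the S alkyl epoxide maps onto C6 (S) with its C–O bond intact. The aryl epoxide is used as the racemate because its carbinol carbon becomes sp2 before the ring closes. Compounds 15 and 16 are therefore pairs of epimers at that carbon, and every compound from 17 on is a single stereoisomer.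

## Route

Step 1
Reactants: 1 1,3-dithiane
Product: 3 2-(tert-butyldimethylsilyl)-1,3-dithiane, via 2-lithio-1,3-dithiane 2 (not isolated)
Conditions: n-BuLi (1.05 equiv), THF, −30 °C; TBSCl (1.1 equiv), −78 °C → rt
Reagents that add atoms: tert-butyldimethylsilyl chloride, CC(C)(C)[Si](C)(C)Cl
Why: Corey–Seebach lithiation of the acidic C2–H followed by C-silylation; the carbanion is fully formed before the electrophile is added, so one silyl group is introduced.

Step 2
Reactants: 4 4-(benzyloxy)benzyl chloride; 5 (S)-epichlorohydrin
Product: 7 (2S)-4-[4-(benzyloxy)phenyl]-1-chlorobutan-2-ol, via 4-(benzyloxy)benzylmagnesium chloride 6 (not isolated)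
Conditions: Mg, THF (dilute, slow addition of 4), 0 °C → rt; CuI (5 mol%), 5, −40 → −20 °C; 1 M HCl
Reagents that add atoms: none
Why: Copper-catalysed Grignard opening of a terminal epoxide at its unsubstituted ring carbon, which under cuprate catalysis at low temperature is faster than displacement of the primary chloride; the stereocentre keeps its C–O bond, so the S configuration of 5 is carried into 7.

Step 3
Reactants: 7 (2S)-4-[4-(benzyloxy)phenyl]-1-chlorobutan-2-ol
Product: 8 (S)-2-{2-[4-(benzyloxy)phenyl]ethyl}oxirane
Conditions: NaOH (2 M aq), THF, 0 °C → rt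
Reagents that add atoms: none
Why: Intramolecular Williamson etherification (3-exo-tet) of the chlorohydrin; the alkoxide attacks the CH2Cl carbon, the stereocentre is not involved and stays S.

Step 4
Reactants: 9 3,4-dihydroxy-5-methoxybenzaldehyde
Product: 10 3,4-bis(benzyloxy)-5-methoxybenzaldehyde
Conditions: BnBr (2.3 equiv), K2CO3, DMF, 60 °C
Reagents that add atoms: benzyl bromide, BrCc1ccccc1
Why: Williamson O-alkylation of both phenoxides; the aldehyde is inert to carbonate.

Step 5
Reactants: 10 3,4-bis(benzyloxy)-5-methoxybenzaldehyde
Product: 11 (±)-2-[3,4-bis(benzyloxy)-5-methoxyphenyl]oxirane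
Conditions: Me3S+ I−, KOt-Bu, DMSO/THF, 0 °C → rt; base-washed silica or used crude
Reagents that add atoms: trimethylsulfonium iodide, C[S+](C)C.[I-]
Why: Corey–Chaykovsky methylene transfer to a non-enolisable aryl aldehyde (ylide addition, then 3-exo-tet closure with loss of dimethyl sulfide); no stereocontrol is sought because this carbon loses its configuration in step 8.

Step 6
Reactants: 3 2-(tert-butyldimethylsilyl)-1,3-dithiane; 8 (S)-2-{2-[4-(benzyloxy)phenyl]ethyl}oxirane; 11 (±)-2-[3,4-bis(benzyloxy)-5-methoxyphenyl]oxirane
Product: 15 (1RS)-1-[3,4-bis(benzyloxy)-5-methoxyphenyl]-2-{2-[(2S)-4-[4-(benzyloxy)phenyl]-2-(tert-butyldimethylsilyloxy)butyl]-1,3-dithian-2-yl}ethan-1-ol, via lithiated silyl dithiane 12 (not isolated), via lithium alkoxide 13 (not isolated), via relayed dithiane anion 14 (not isolated)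
Conditions: 3 (1.15 equiv), t-BuLi, Et2O, −78 → −45 °C; 8 (1.0 equiv), −78 → −25 °C; then 11 (1.4 equiv), HMPA (0.3–1 equiv), Et2O/THF, −78 → 0 °C; H2O
Reagents that add atoms: none
Why: tert-Butyllithium removes the C2–H of 3 to give 12, which opens 8 by SN2 attack at its CH2 carbon and forms C4–C5 and alkoxide 13. In ether alone 13 is stable; when HMPA is added the silyl group moves from carbon to the 1,4-related oxygen (Brook rearrangement), giving the silyl ether carbanion 14, which opens 11 at its CH2 carbon and forms C3–C4. The closest known reaction type is the one-flask coupling of 2-silyl-1,3-dithianes with two different epoxides under solvent-gated 1,4-Brook rearrangement, itself an extension of Corey–Seebach epoxide alkylation. No ring is closed and no stereocentre is created: C6 enters as S with its C–O bond untouched, and the benzylic carbinol carbon enters in both configurations. The step needs attack at the terminal carbon of each epoxide and a strict order of addition. The first is secured by the bulk of the tertiary carbanions 12 and 14 and, for 11, by HMPA keeping lithium from activating the benzylic C–O bond, while the 4-alkoxy group is twisted by its two ortho neighbours and donates only weakly. The second is secured by running the first opening to completion in ether before the polar additive is introduced together with 11.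

Step 7
Reactants: 15 coupled dithiane (both C1 epimers)
Product: 16 (1RS,5S)-1-[3,4-bis(benzyloxy)-5-methoxyphenyl]-7-[4-(benzyloxy)phenyl]-5-(tert-butyldimethylsilyloxy)-1-hydroxyheptan-3-one
Conditions: MeI (10 equiv), CaCO3, MeCN/H2O (9:1), 45 °C
Reagents that add atoms: water, O
Why: S-alkylative hydrolysis of the dithioacetal (sulfonium formation, then water adds to the thionium ion); the conditions are neither oxidising nor halogenating, so the alkoxyarenes, the silyl ether and the buffered β-hydroxy ketone survive.

Step 8
Reactants: 16 β-hydroxy-β'-silyloxy ketone (both C1 epimers)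
Product: 19 (2S,6S)-2-[3,4-bis(benzyloxy)-5-methoxyphenyl]-6-{2-[4-(benzyloxy)phenyl]ethyl}oxan-4-one, via silyloxy enone 17 (not isolated), via hydroxy enone 18 (not isolated)
Conditions: TsOH·H2O (1 equiv), MeCN/H2O (10:1), rt → 45 °C
Reagents that add atoms: none
Why: Acid-mediated cascade: the benzylic β-hydroxy ketone dehydrates to the E enone 17 while the C6 oxygen is still silylated, the silyl ether is then hydrolysed to 18, and the C6 hydroxyl adds to C2 by a reversible 6-endo-trig oxa-Michael reaction; under equilibration the aryl group settles equatorial, cis to the C6 chain, so the untouched S centre at C6 sets C2 as S and both epimers of 16 converge.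

Step 9
Reactants: 19 (2S,6S)-pyranone
Product: 20 (2S,4R,6S)-2-[3,4-bis(benzyloxy)-5-methoxyphenyl]-6-{2-[4-(benzyloxy)phenyl]ethyl}oxan-4-ol
Conditions: NaBH4, MeOH/THF, −40 → 0 °C
Reagents that add atoms: none
Why: Borohydride reduction of a conformationally fixed cyclohexanone-type ketone; the small hydride attacks axially on the chair with both substituents equatorial and gives the equatorial, all-cis 4R alcohol.

Step 10
Reactants: 20 tribenzyl ether
Product: 21 (2S,4R,6S)-2-(3,4-dihydroxy-5-methoxyphenyl)-6-[2-(4-hydroxyphenyl)ethyl]oxan-4-ol
Conditions: H2 (1 atm), 10% Pd/C, EtOAc/MeOH, rt, stopped at full debenzylation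
Reagents that add atoms: none
Why: Catalytic hydrogenolysis of three aryl benzyl ethers; the ring C2–O1 bond, a secondary benzylic dialkyl ether, is cleaved far more slowly, and no stereocentre is touched.

## Compound list

1 | 1,3-dithiane | C1CSCSC1 | starting material
2 | 2-lithio-1,3-dithiane | [Li]C1SCCCS1 | intermediate (not isolated)
3 | 2-(tert-butyldimethylsilyl)-1,3-dithiane | CC(C)(C)[Si](C)(C)C1SCCCS1 | intermediate
4 | 4-(benzyloxy)benzyl chloride | ClCc1ccc(OCc2ccccc2)cc1 | starting material
5 | (S)-epichlorohydrin, (2S)-2-(chloromethyl)oxirane | ClC[C@@H]1CO1 | starting material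
6 | 4-(benzyloxy)benzylmagnesium chloride | Cl[Mg]Cc1ccc(OCc2ccccc2)cc1 | intermediate (not isolated)
7 | (2S)-4-[4-(benzyloxy)phenyl]-1-chlorobutan-2-ol | ClC[C@@H](O)CCc1ccc(OCc2ccccc2)cc1 | intermediate
8 | (S)-2-{2-[4-(benzyloxy)phenyl]ethyl}oxirane | O(Cc1ccccc1)c1ccc(CC[C@H]2CO2)cc1 | intermediate
9 | 3,4-dihydroxy-5-methoxybenzaldehyde (5-hydroxyvanillin) | COc1cc(C=O)cc(O)c1O | starting material
10 | 3,4-bis(benzyloxy)-5-methoxybenzaldehyde | COc1cc(C=O)cc(OCc2ccccc2)c1OCc3ccccc3 | intermediate
11 | (±)-2-[3,4-bis(benzyloxy)-5-methoxyphenyl]oxirane (racemate) | COc1cc(C2CO2)cc(OCc3ccccc3)c1OCc4ccccc4 | intermediate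
12 | 2-lithio-2-(tert-butyldimethylsilyl)-1,3-dithiane | [Li]C1([Si](C)(C)C(C)(C)C)SCCCS1 | intermediate (not isolated)
13 | lithium (2S)-4-[4-(benzyloxy)phenyl]-1-[2-(tert-butyldimethylsilyl)-1,3-dithian-2-yl]butan-2-olate | [Li]O[C@@H](CCc1ccc(OCc2ccccc2)cc1)CC1([Si](C)(C)C(C)(C)C)SCCCS1 | intermediate (not isolated)
14 | 2-lithio-2-[(2S)-4-[4-(benzyloxy)phenyl]-2-(tert-butyldimethylsilyloxy)butyl]-1,3-dithiane | [Li]C1(C[C@H](CCc2ccc(OCc3ccccc3)cc2)O[Si](C)(C)C(C)(C)C)SCCCS1 | intermediate (not isolated)
15 | (1RS)-1-[3,4-bis(benzyloxy)-5-methoxyphenyl]-2-{2-[(2S)-4-[4-(benzyloxy)phenyl]-2-(tert-butyldimethylsilyloxy)butyl]-1,3-dithian-2-yl}ethan-1-ol (both C1 epimers, S at the silyloxy carbon) | COc1cc(C(O)CC2(C[C@H](CCc3ccc(OCc4ccccc4)cc3)O[Si](C)(C)C(C)(C)C)SCCCS2)cc(OCc5ccccc5)c1OCc6ccccc6 | intermediate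
16 | (1RS,5S)-1-[3,4-bis(benzyloxy)-5-methoxyphenyl]-7-[4-(benzyloxy)phenyl]-5-(tert-butyldimethylsilyloxy)-1-hydroxyheptan-3-one (both C1 epimers) | COc1cc(C(O)CC(=O)C[C@H](CCc2ccc(OCc3ccccc3)cc2)O[Si](C)(C)C(C)(C)C)cc(OCc4ccccc4)c1OCc5ccccc5 | intermediate
17 | (1E,5S)-1-[3,4-bis(benzyloxy)-5-methoxyphenyl]-7-[4-(benzyloxy)phenyl]-5-(tert-butyldimethylsilyloxy)hept-1-en-3-one | COc1cc(/C=C/C(=O)C[C@H](CCc2ccc(OCc3ccccc3)cc2)O[Si](C)(C)C(C)(C)C)cc(OCc4ccccc4)c1OCc5ccccc5 | intermediate (not isolated)
18 | (1E,5S)-1-[3,4-bis(benzyloxy)-5-methoxyphenyl]-7-[4-(benzyloxy)phenyl]-5-hydroxyhept-1-en-3-one | COc1cc(/C=C/C(=O)C[C@H](CCc2ccc(OCc3ccccc3)cc2)O)cc(OCc4ccccc4)c1OCc5ccccc5 | intermediate (not isolated)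
19 | (2S,6S)-2-[3,4-bis(benzyloxy)-5-methoxyphenyl]-6-{2-[4-(benzyloxy)phenyl]ethyl}oxan-4-one (2,6-cis) | COc1cc([C@@H]2CC(=O)C[C@H](CCc3ccc(OCc4ccccc4)cc3)O2)cc(OCc5ccccc5)c1OCc6ccccc6 | intermediate
20 | (2S,4R,6S)-2-[3,4-bis(benzyloxy)-5-methoxyphenyl]-6-{2-[4-(benzyloxy)phenyl]ethyl}oxan-4-ol (all-cis) | COc1cc([C@@H]2C[C@H](O)C[C@H](CCc3ccc(OCc4ccccc4)cc3)O2)cc(OCc5ccccc5)c1OCc6ccccc6 | intermediate
21 | (2S,4R,6S)-2-(3,4-dihydroxy-5-methoxyphenyl)-6-[2-(4-hydroxyphenyl)ethyl]oxan-4-ol | COc1cc([C@@H]2C[C@H](O)C[C@H](CCc3ccc(O)cc3)O2)cc(O)c1O | target

## Step count and least certain steps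

Total step count: 10. Longest linear sequence: 7 steps (steps 2, 3, 6, 7, 8, 9, 10 from 4; the branch from 9 through steps 4 and 5 is equally long).

**Step 6 (key step).** The electron-rich aryl epoxide 11 is the weak point. The slow, hindered carbanion 14 leaves time for attack at the benzylic carbon or for lithium-induced isomerisation of 11 to an arylacetaldehyde. A second concern is the relay running out of order: silyl migration before 8 is consumed would lead to incorporation of two molecules of 8. The fallback avoids both the aryl epoxide and the relay; it sets out from 8 and 10 and returns at 16.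
- Commercial 2-methyl-1,3-dithiane is lithiated (n-BuLi, THF) to 2-lithio-2-methyl-1,3-dithiane F1.
- F1 opens 8 at its terminal carbon to give (2S)-4-[4-(benzyloxy)phenyl]-1-(2-methyl-1,3-dithian-2-yl)butan-2-ol F2.
- Silylation (TBSCl, imidazole, DMF) gives 2-[(2S)-4-[4-(benzyloxy)phenyl]-2-(tert-butyldimethylsilyloxy)butyl]-2-methyl-1,3-dithiane F3.
- Alkylative hydrolysis (MeI, CaCO3, aqueous MeCN) gives (4S)-6-[4-(benzyloxy)phenyl]-4-(tert-butyldimethylsilyloxy)hexan-2-one F4.
- Regioselective enolisation on the methyl side (Bu2BOTf, i-Pr2NEt, CH2Cl2, −78 °C) gives the dibutylboron enolate F5, whose aldol addition to 10 gives 16 as the same pair of epimers.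

**Step 8.** The three acid-driven events may not stay in the intended order. Early desilylation followed by elimination towards C5–C6 would, through the 2R epimer, erode enantiopurity; the benzylic cation may also alkylate another electron-rich ring; desilylation may stall. The fallback separates the events under non-ionising conditions; it sets out from 16 and returns at 19. Mesylation (MsCl, Et3N, CH2Cl2, 0 °C) gives (1RS,5S)-1-[3,4-bis(benzyloxy)-5-methoxyphenyl]-7-[4-(benzyloxy)phenyl]-5-(tert-butyldimethylsilyloxy)-3-oxoheptyl methanesulfonate F6. F6 undergoes E1cB elimination in the same flask to 17, which is isolated. Fluoride desilylation (HF·pyridine, THF) then gives 18, which closes to 19.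

**Step 2.** Formation of the electron-rich benzylic Grignard reagent 6 may be accompanied by Wurtz homocoupling. In the opening, direct displacement of chloride (which gives the enantiomeric series) or a second addition after premature epoxide closure may compete. The fallback reverses the polarity of the C–C bond formation and takes the configuration from a resolution; it sets out from 4 and returns at 8.
- Commercial allylmagnesium bromide displaces the benzylic chloride of 4 (THF, 0 °C) to give 1-(benzyloxy)-4-(but-3-en-1-yl)benzene F7.
- mCPBA (CH2Cl2) gives (±)-2-{2-[4-(benzyloxy)phenyl]ethyl}oxirane F8.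
- Hydrolytic kinetic resolution with (S,S)-(salen)Co(III)OAc and 0.55 equiv of water, the catalyst enantiomer expected to hydrolyse the R epoxide, leaves 8. The sense is to be confirmed on the product before use.

**Step 10.** Over-reduction is the concern: once the para-phenol is unmasked, the benzylic C2–O1 bond of the electron-rich ring may be hydrogenolysed and the ring opened. The fallback is non-reductive and sets out from 20 and returns at 21: Lewis-acid debenzylation with BCl3 and pentamethylbenzene as cation scavenger (CH2Cl2, −78 °C), which leaves the aryl methyl ether in place and makes no new intermediate.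

## Further compounds

F1 | step 6 | 2-lithio-2-methyl-1,3-dithiane | [Li]C1(C)SCCCS1
F2 | step 6 | (2S)-4-[4-(benzyloxy)phenyl]-1-(2-methyl-1,3-dithian-2-yl)butan-2-ol | CC1(C[C@@H](O)CCc2ccc(OCc3ccccc3)cc2)SCCCS1
F3 | step 6 | 2-[(2S)-4-[4-(benzyloxy)phenyl]-2-(tert-butyldimethylsilyloxy)butyl]-2-methyl-1,3-dithiane | CC1(C[C@H](CCc2ccc(OCc3ccccc3)cc2)O[Si](C)(C)C(C)(C)C)SCCCS1
F4 | step 6 | (4S)-6-[4-(benzyloxy)phenyl]-4-(tert-butyldimethylsilyloxy)hexan-2-one | CC(=O)C[C@H](CCc1ccc(OCc2ccccc2)cc1)O[Si](C)(C)C(C)(C)C
F5 | step 6 | dibutylboron enolate of F4, (4S)-6-[4-(benzyloxy)phenyl]-4-(tert-butyldimethylsilyloxy)hex-1-en-2-yl dibutylborinate | C=C(OB(CCCC)CCCC)C[C@H](CCc1ccc(OCc2ccccc2)cc1)O[Si](C)(C)C(C)(C)C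
F6 | step 8 | (1RS,5S)-1-[3,4-bis(benzyloxy)-5-methoxyphenyl]-7-[4-(benzyloxy)phenyl]-5-(tert-butyldimethylsilyloxy)-3-oxoheptyl methanesulfonate | COc1cc(C(OS(C)(=O)=O)CC(=O)C[C@H](CCc2ccc(OCc3ccccc3)cc2)O[Si](C)(C)C(C)(C)C)cc(OCc4ccccc4)c1OCc5ccccc5
F7 | step 2 | 1-(benzyloxy)-4-(but-3-en-1-yl)benzene | C=CCCc1ccc(OCc2ccccc2)cc1
F8 | step 2 | (±)-2-{2-[4-(benzyloxy)phenyl]ethyl}oxirane | O(Cc1ccccc1)c1ccc(CCC2CO2)cc1
F0 | step 10 | none | none
A1 | alternative 1 | (2S,6S)-2-[3,4-bis(benzyloxy)-5-methoxyphenyl]-6-{2-[4-(pivaloyloxy)phenyl]ethyl}tetrahydro-4H-pyran-4-one | COc1cc([C@@H]2CC(=O)C[C@H](CCc3ccc(OC(=O)C(C)(C)C)cc3)O2)cc(OCc4ccccc4)c1OCc5ccccc5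
A2 | alternative 1 | 4-[(3S)-5-acetoxy-3-{[3,4-bis(benzyloxy)-5-methoxyphenyl]methoxy}hex-5-en-1-yl]phenyl 2,2-dimethylpropanoate | C=C(OC(C)=O)C[C@H](CCc1ccc(OC(=O)C(C)(C)C)cc1)OCc1cc(OC)c(OCc2ccccc2)c(OCc2ccccc2)c1
A3 | alternative 2 | (2S,4R,6R)-2-[3,4-bis(benzyloxy)-5-methoxyphenyl]-6-{(E)-2-[4-(benzyloxy)phenyl]ethenyl}-4-(tert-butyldimethylsilyloxy)tetrahydro-2H-pyran | COc1cc([C@@H]2C[C@H](O[Si](C)(C)C(C)(C)C)C[C@H](/C=C/c3ccc(OCc4ccccc4)cc3)O2)cc(OCc5ccccc5)c1OCc6ccccc6
A4 | alternative 2 | (1S,3R,5E,7R)-1-[3,4-bis(benzyloxy)-5-methoxyphenyl]-7-[4-(benzyloxy)phenyl]-3-(tert-butyldimethylsilyloxy)hept-5-ene-1,7-diol | COc1cc([C@@H](O)C[C@H](O[Si](C)(C)C(C)(C)C)C/C=C/[C@@H](O)c2ccc(OCc3ccccc3)cc2)cc(OCc4ccccc4)c1OCc5ccccc5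
A5 | alternative 3 | (2S,6S)-2-[3,4-bis(benzyloxy)-5-methoxyphenyl]-6-{2-[4-(benzyloxy)phenyl]ethyl}tetrahydro-4H-pyran-4-one | COc1cc([C@@H]2CC(=O)C[C@H](CCc3ccc(OCc4ccccc4)cc3)O2)cc(OCc5ccccc5)c1OCc6ccccc6
A6 | alternative 3 | (2R,6S)-6-[3,4-bis(benzyloxy)-5-methoxyphenyl]-2-{2-[4-(benzyloxy)phenyl]ethyl}-4-methylidene-1,3-dioxane (2,6-cis) | C=C1C[C@@H](c2cc(OC)c(OCc3ccccc3)c(OCc4ccccc4)c2)O[C@@H](CCc5ccc(OCc6ccccc6)cc5)O1
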